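**Plan**
Retrosynthesis: cut C3=C15 (Wittig bromomethylenation of an enone), return C4–C5 to the dienone level, then cut C6–C11; further back C9–C10 (methallylation) and C7–C8 (ketone allylation).
Enabling feature: ring B (C1=C2, C3, C4, C5 around spiro C6) is the carbon frame of a para-oxygenated benzene ring with C6 as its ipso carbon, and C11, the CMe2 carbon of ring A (C6–C7–C8–C9–C10–C11), is tertiary and can carry a positive charge.
Forward: the chain C7–C11 is built on 4'-hydroxyacetophenone (ring B still an arene), ring A is closed onto the ipso carbon while ring B becomes a cyclohexadienone, then one dienone alkene is saturated and C3=O is olefinated.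
Stereochemistry: C7 from a catalyst-controlled ketone allylboration; C9 from a reagent-controlled methallylboration followed by Appel inversion on the open chain; C6 from a C7–OH-directed hydrogenation that selects one of the two dienone alkenes; the E alkene from the Wittig step.

Key step: step 8

Atom numbers are those of the target: C1–C5 ring B, C6 spiro, C7–C11 ring A, C15 the bromomethylene carbon.
Assumption: in step 3 the (S)-3,3'-dibromobinaphthol is taken to deliver the S carbinol, by analogy with the sense known for simple aryl methyl ketones; should the sense be the opposite, the R diol is used and nothing else changes.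

Step 1
Reactants: 1 4'-hydroxyacetophenone
Product: 2 1-[4-(tert-butyldimethylsilyloxy)phenyl]ethanone
Conditions: TBSCl, imidazole, DMF, rt
Reagents that add atoms: tert-butyldimethylsilyl chloride, CC(C)(C)[Si](C)(C)Cl
Why: Imidazole-promoted O-silylation of a phenol is routine and gives the aryl silyl ether that later serves both as protecting group and as the para-oxygen donor of the spirocyclisation.

Step 2
Reactants: 3 triisopropyl borate; 4 allylmagnesium bromide
Product: 6 allyldiisopropoxyborane, via magnesium borate complex 5 (not isolated)
Conditions: Et2O, −78 °C to rt; then HCl in Et2O, 0 °C; filtration, distillation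
Reagents that add atoms: none
Why: Addition of the allyl Grignard reagent to the trialkyl borate gives an ate complex whose acidolysis releases the allylboronic ester, the standard preparation of this reagent.

Step 3
Reactants: 2 1-[4-(tert-butyldimethylsilyloxy)phenyl]ethanone; 6 allyldiisopropoxyborane
Product: 8 (2S)-2-[4-(tert-butyldimethylsilyloxy)phenyl]pent-4-en-2-ol, via borate ester 7 (not isolated)
Conditions: (S)-3,3'-dibromo-1,1'-bi-2-naphthol (15 mol%), PhCF3/toluene 3:1, −35 °C; then H2O
Reagents that add atoms: none
Why: Chiral-diol-catalysed asymmetric allylboration of an aryl methyl ketone, in which exchange of one isopropoxy group for the binaphthol gives a more Lewis acidic boronate that transfers allyl through a closed chair transition state to one ketone face and so sets C7 as S under catalyst control.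

Step 4
Reactants: 8 (2S)-2-[4-(tert-butyldimethylsilyloxy)phenyl]pent-4-en-2-ol
Product: 9 tert-butyldimethyl{4-[(2S)-2-(triethylsilyloxy)pent-4-en-2-yl]phenoxy}silane
Conditions: TESOTf, 2,6-lutidine, CH2Cl2, −78 to 0 °C
Reagents that add atoms: triethylsilyl triflate, CC[Si](CC)(CC)OS(=O)(=O)C(F)(F)F
Why: Silyl triflate with 2,6-lutidine silylates hindered tertiary alcohols at low temperature without ionising the benzylic position, and the triethylsilyl group is chosen because it is bulky enough to keep the C7 oxygen from acting as a nucleophile in step 8 and still comes off with buffered fluoride.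

Step 5
Reactants: 9 tert-butyldimethyl{4-[(2S)-2-(triethylsilyloxy)pent-4-en-2-yl]phenoxy}silane
Product: 11 (3S)-3-[4-(tert-butyldimethylsilyloxy)phenyl]-3-(triethylsilyloxy)butanal, via ozonide 10 (not isolated)
Conditions: O3, CH2Cl2, −78 °C (Sudan Red 7B end point); then PPh3, −78 °C to rt
Reagents that add atoms: ozone, [O-][O+]=O
Why: Ozonolysis with reductive work-up cleaves the terminal alkene to the aldehyde, the monosubstituted alkene reacting much faster with ozone at −78 °C than the silyloxy arene.

Step 6
Reactants: 11 (3S)-3-[4-(tert-butyldimethylsilyloxy)phenyl]-3-(triethylsilyloxy)butanal; 12 2-methylallylmagnesium chloride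
Product: 15 (2S,4S)-2-[4-(tert-butyldimethylsilyloxy)phenyl]-6-methyl-2-(triethylsilyloxy)hept-6-en-4-ol, via methallylborane 13 (not isolated), via borinate ester 14 (not isolated)
Conditions: 12, (−)-B-methoxydiisopinocampheylborane, Et2O, −78 °C to rt; then 11, −78 °C; then pH 7 buffer, MeOH, 30% H2O2, 0 °C to rt
Reagents that add atoms: none
Why: Asymmetric methallylboration with a diisopinocampheylborane, in which the (+)-α-pinene-derived reagent adds through a closed chair transition state to the Si face of the aldehyde and sets the carbinol carbon (C9) as S under reagent control, the remote quaternary C7 having little influence.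

Step 7
Reactants: 15 (2S,4S)-2-[4-(tert-butyldimethylsilyloxy)phenyl]-6-methyl-2-(triethylsilyloxy)hept-6-en-4-ol
Product: 16 tert-butyl{4-[(2S,4R)-4-bromo-6-methyl-2-(triethylsilyloxy)hept-6-en-2-yl]phenoxy}dimethylsilane
Conditions: CBr4, PPh3, 2,6-lutidine, CH2Cl2, 0 °C to rt
Reagents that add atoms: carbon tetrabromide, BrC(Br)(Br)Br
Why: Appel reaction, in which bromide displaces the alkoxyphosphonium group by SN2 with inversion and turns the 4S alcohol into the 4R bromide (C9 of the target); it is done on the open chain because after ring closure the backside of C9 would be shielded by the syn-axial methyl groups on C7 and C11.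

Step 8
Reactants: 16 tert-butyl{4-[(2S,4R)-4-bromo-6-methyl-2-(triethylsilyloxy)hept-6-en-2-yl]phenoxy}dimethylsilane
Product: 17 (7S,9R)-9-bromo-7,11,11-trimethyl-7-(triethylsilyloxy)spiro[5.5]undeca-1,4-dien-3-one
Conditions: (R,R)-N,N'-bis(3,5-di-tert-butylsalicylidene)-1,2-cyclohexanediaminocobalt (divalent cobalt, 5 mol%), N-fluoro-2,4,6-trimethylpyridinium triflate, (Me2SiH)2O, PhCF3 (0.01 M), 0 °C to rt; then aq. NaHCO3
Reagents that add atoms: none
Why: Proposed new method: a trivalent cobalt hydride, formed from the cobalt salen complex, the N-fluoropyridinium oxidant and the silane, transfers a hydrogen atom to the CH2 terminus of the isopropenyl group, the tertiary C11 radical is oxidised through an alkylcobalt species of tetravalent cobalt to a C11 cation equivalent, the arene carbon para to OTBS (C6) attacks it, and the resulting O-silylated dienone cation passes its silyl group to triflate or collidine to leave the neutral dienone. The closest known reaction types are cobalt-catalysed hydrogen-atom-transfer radical–polar crossover hydroarylation and hydroalkoxylation of unactivated alkenes and the electrophilic ipso-cyclisation of para-silyloxy or para-methoxy arenes to spirocyclohexadienones; neither has been shown for a tertiary cation closing onto an ipso carbon that bears a carbinol carbon. Ring A closes by 6-exo-trig attack on the ipso carbon (bond C6–C11), while ring B is not closed but dearomatised. No stereocentre is created, because C6 carries two identical dienone arms, and C7 and C9 are carried through unchanged. The step needs ipso attack over ortho attack, C-capture over capture by the C7 oxygen, and loss of the aryl silyl group faster than cleavage of the C6–C7 bond of the adduct; the tether length (ortho attack would need a seven-membered ring) and the para-silyloxy group (only the ipso adduct is an oxocarbenium ion) secure the first. The triethylsilyl cap together with the relative configuration secures the second, since the chair leading to ring A has C7–CH3 and C9–Br equatorial whereas the chair leading to a tetrahydropyran would force C7–CH3 syn-axial to a C11 methyl; the near-neutral medium and the readily transferred aryl silyl group are meant to secure the third.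

Step 9
Reactants: 17 (7S,9R)-9-bromo-7,11,11-trimethyl-7-(triethylsilyloxy)spiro[5.5]undeca-1,4-dien-3-one
Product: 18 (7S,9R)-9-bromo-7-hydroxy-7,11,11-trimethylspiro[5.5]undeca-1,4-dien-3-one
Conditions: HF·pyridine, pyridine, THF, 0 °C to rt; pH 7 buffer quench
Reagents that add atoms: none
Why: Fluoride cleavage of the triethylsilyl ether in a pyridine-buffered, non-basic medium frees the tertiary alcohol without forming an alkoxide, which could otherwise break the C6–C7 bond in a retro-aldol-type fragmentation that restores the aromatic ring.

Step 10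
Reactants: 18 (7S,9R)-9-bromo-7-hydroxy-7,11,11-trimethylspiro[5.5]undeca-1,4-dien-3-one
Product: 19 (6S,7S,9R)-9-bromo-7-hydroxy-7,11,11-trimethylspiro[5.5]undec-1-en-3-one
Conditions: H2 (1 atm, one equivalent taken up), [Ir(cod)(PCy3)(py)]PF6 (5 mol%), CH2Cl2, 0 °C
Reagents that add atoms: none
Why: Hydroxyl-directed hydrogenation with a cationic iridium catalyst: in the preferred chair of ring A (C9–Br and C7–CH3 equatorial, C7–OH axial) the hydroxyl is gauche to the equatorial dienone arm and anti to the axial one, so the oxygen-bound iridium hydride can reach only the alkene of the arm cis to the hydroxyl, and its saturation (C4–C5) makes C6 a stereocentre of S configuration.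

Step 11
Reactants: 19 (6S,7S,9R)-9-bromo-7-hydroxy-7,11,11-trimethylspiro[5.5]undec-1-en-3-one
Product: 21 (3E,6S,7S,9R)-9-bromo-3-(bromomethylidene)-7,11,11-trimethylspiro[5.5]undec-1-en-7-ol, via phosphorus ylide 20 (not isolated)
Conditions: (bromomethyl)triphenylphosphonium bromide, KOtBu (slight deficit to the salt), THF, −78 °C; then 19, −78 °C to rt; chromatography on AgNO3-impregnated silica
Reagents that add atoms: (bromomethyl)triphenylphosphonium bromide, BrC[P+](c1ccccc1)(c1ccccc1)c1ccccc1.[Br-]
Why: Wittig olefination of the enone carbonyl (1,2-addition) with bromomethylenetriphenylphosphorane, generated with a deficit of base so that the tertiary alcohol is not deprotonated; the bulkier sp3 arm C4H2–C5H2 is expected to turn away from the phosphorus phenyl groups in the oxaphosphetane-forming transition state, which places bromine cis to C4 (E), and the Z isomer is to be removed by chromatography.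

**Compound list**
1 | 4'-hydroxyacetophenone | CC(=O)c1ccc(O)cc1 | starting material
2 | 1-[4-(tert-butyldimethylsilyloxy)phenyl]ethanone | CC(=O)c1ccc(O[Si](C)(C)C(C)(C)C)cc1 | intermediate
3 | triisopropyl borate | CC(C)OB(OC(C)C)OC(C)C | starting material
4 | allylmagnesium bromide | C=CC[Mg]Br | starting material
5 | bromomagnesium allyltriisopropoxyborate | C=CC[B-](OC(C)C)(OC(C)C)OC(C)C.[Mg+2].[Br-] | intermediate (not isolated)
6 | allyldiisopropoxyborane | C=CCB(OC(C)C)OC(C)C | intermediate
7 | diisopropyl (2S)-2-[4-(tert-butyldimethylsilyloxy)phenyl]pent-4-en-2-yl borate | C=CC[C@](C)(OB(OC(C)C)OC(C)C)c1ccc(O[Si](C)(C)C(C)(C)C)cc1 | intermediate (not isolated)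
8 | (2S)-2-[4-(tert-butyldimethylsilyloxy)phenyl]pent-4-en-2-ol | C=CC[C@](C)(O)c1ccc(O[Si](C)(C)C(C)(C)C)cc1 | intermediate
9 | tert-butyldimethyl{4-[(2S)-2-(triethylsilyloxy)pent-4-en-2-yl]phenoxy}silane | C=CC[C@](C)(O[Si](CC)(CC)CC)c1ccc(O[Si](C)(C)C(C)(C)C)cc1 | intermediate
10 | 3-{(2S)-2-[4-(tert-butyldimethylsilyloxy)phenyl]-2-(triethylsilyloxy)propyl}-1,2,4-trioxolane (epimers at the ring carbon) | C1OC(C[C@](C)(O[Si](CC)(CC)CC)c2ccc(O[Si](C)(C)C(C)(C)C)cc2)OO1 | intermediate (not isolated)
11 | (3S)-3-[4-(tert-butyldimethylsilyloxy)phenyl]-3-(triethylsilyloxy)butanal | O=CC[C@](C)(O[Si](CC)(CC)CC)c1ccc(O[Si](C)(C)C(C)(C)C)cc1 | intermediate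
12 | 2-methylallylmagnesium chloride | C=C(C)C[Mg]Cl | starting material
13 | (−)-B-(2-methylallyl)diisopinocampheylborane | C=C(C)CB([C@@H]1C[C@@H]2C[C@H]([C@H]1C)C2(C)C)[C@@H]1C[C@@H]2C[C@H]([C@H]1C)C2(C)C | intermediate (not isolated)
14 | diisopinocampheylborinate of alcohol 15 | C=C(C)C[C@H](OB([C@@H]1C[C@@H]2C[C@H]([C@H]1C)C2(C)C)[C@@H]1C[C@@H]2C[C@H]([C@H]1C)C2(C)C)C[C@](C)(O[Si](CC)(CC)CC)c1ccc(O[Si](C)(C)C(C)(C)C)cc1 | intermediate (not isolated)
15 | (2S,4S)-2-[4-(tert-butyldimethylsilyloxy)phenyl]-6-methyl-2-(triethylsilyloxy)hept-6-en-4-ol | C=C(C)C[C@H](O)C[C@](C)(O[Si](CC)(CC)CC)c1ccc(O[Si](C)(C)C(C)(C)C)cc1 | intermediate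
16 | tert-butyl{4-[(2S,4R)-4-bromo-6-methyl-2-(triethylsilyloxy)hept-6-en-2-yl]phenoxy}dimethylsilane | C=C(C)C[C@@H](Br)C[C@](C)(O[Si](CC)(CC)CC)c1ccc(O[Si](C)(C)C(C)(C)C)cc1 | intermediate
17 | (7S,9R)-9-bromo-7,11,11-trimethyl-7-(triethylsilyloxy)spiro[5.5]undeca-1,4-dien-3-one | CC1(C)C[C@@H](Br)C[C@](C)(O[Si](CC)(CC)CC)C12C=CC(=O)C=C2 | intermediate
18 | (7S,9R)-9-bromo-7-hydroxy-7,11,11-trimethylspiro[5.5]undeca-1,4-dien-3-one | CC1(C)C[C@@H](Br)C[C@](C)(O)C12C=CC(=O)C=C2 | intermediate
19 | (6S,7S,9R)-9-bromo-7-hydroxy-7,11,11-trimethylspiro[5.5]undec-1-en-3-one | CC1(C)C[C@@H](Br)C[C@](C)(O)[C@@]12C=CC(=O)CC2 | intermediate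
20 | bromomethylenetriphenylphosphorane | BrC=P(c1ccccc1)(c1ccccc1)c1ccccc1 | intermediate (not isolated)
21 | (3E,6S,7S,9R)-9-bromo-3-(bromomethylidene)-7,11,11-trimethylspiro[5.5]undec-1-en-7-ol | CC1(C)C[C@@H](Br)C[C@](C)(O)[C@@]12C=C/C(=C/Br)CC2 | target

**Step count**
Total: 11 steps. Longest linear sequence: 10 steps (steps 1 and 3–11 from 4'-hydroxyacetophenone); step 2 is a one-step side branch that prepares the allylboronate.

**Steps most likely to fail**

Step 8 (the new method). Three processes may divert it:
- capture of the C11 cation by the C7 silyl ether oxygen, with loss of the silyl group, to give a tetrahydropyran;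
- cleavage of the C6–C7 bond of the spiro adduct with rearomatisation, a net shift of the aryl group from C7 to C11 that leaves a methyl ketone;
- simple reduction or isomerisation of the alkene.

Fallback from 16, by known reaction types. Cobalt-catalysed Markovnikov hydrochlorination of the 1,1-disubstituted alkene (the same cobalt salen complex, TsCl, PhSiH3, EtOH) gives tert-butyl{4-[(2S,4S)-4-bromo-6-chloro-6-methyl-2-(triethylsilyloxy)heptan-2-yl]phenoxy}dimethylsilane F1. Selective cleavage of the aryl silyl ether with KHF2 in MeOH gives 4-[(2S,4S)-4-bromo-6-chloro-6-methyl-2-(triethylsilyloxy)heptan-2-yl]phenol F2. Ionisation of the tertiary chloride with AgOTf and 2,6-di-tert-butylpyridine in hexafluoroisopropanol/CH2Cl2 at low temperature then lets the free phenol alkylate through its para carbon (Ar1-6 closure, a known dearomatising phenol alkylation). The phenol proton is lost at once, which shortens the life of the cationic adduct, and the route is rejoined at 17.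

Step 11. Two processes may fail: weak geometric control in the olefination (the vinyl and the methylene arm of the ketone differ little in size, so much Z isomer may form), and base-induced cleavage of C6–C7 if an alkoxide forms.

Fallback from 19. α-Iodination of the enone (I2, pyridine, CH2Cl2) gives (6S,7S,9R)-9-bromo-7-hydroxy-2-iodo-7,11,11-trimethylspiro[5.5]undec-1-en-3-one F3. The same Wittig reagent then gives (3E,6S,7S,9R)-9-bromo-3-(bromomethylidene)-2-iodo-7,11,11-trimethylspiro[5.5]undec-1-en-7-ol F4, in which allylic strain with the C2 iodine forces the bromine to the C4 side. Selective hydrogenolysis of the vinyl C–I bond with Pd(PPh3)4 (zerovalent palladium) and Bu3SnH, which leaves the vinyl and alkyl bromides, returns to the route at 21.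

Step 10. The process at risk is discrimination between the two dienone alkenes: undirected hydrogenation of the distal alkene or over-reduction may compete. The free carbinol dienone 18 is also prone to C6–C7 fragmentation while it waits.

Fallback from 17, which keeps the silyl ether and uses catalyst control in place of hydroxyl direction. A copper hydride desymmetrising conjugate reduction of the 4,4-disubstituted cyclohexadienone (Cu(OAc)2, the enantiomer of DTBM-SEGPHOS matched to the C4=C5 arm, found by trying both, (EtO)2MeSiH, t-BuOH, toluene) gives (6S,7S,9R)-9-bromo-7,11,11-trimethyl-7-(triethylsilyloxy)spiro[5.5]undec-1-en-3-one F5. Desilylation with HF·pyridine then returns to the route at 19, where the enone no longer has aromatisation as a driving force for fragmentation.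

**Further compounds**
F1 | step 8 | tert-butyl{4-[(2S,4S)-4-bromo-6-chloro-6-methyl-2-(triethylsilyloxy)heptan-2-yl]phenoxy}dimethylsilane | CC(C)(Cl)C[C@@H](Br)C[C@](C)(O[Si](CC)(CC)CC)c1ccc(O[Si](C)(C)C(C)(C)C)cc1
F2 | step 8 | 4-[(2S,4S)-4-bromo-6-chloro-6-methyl-2-(triethylsilyloxy)heptan-2-yl]phenol | CC(C)(Cl)C[C@@H](Br)C[C@](C)(O[Si](CC)(CC)CC)c1ccc(O)cc1
F3 | step 11 | (6S,7S,9R)-9-bromo-7-hydroxy-2-iodo-7,11,11-trimethylspiro[5.5]undec-1-en-3-one | CC1(C)C[C@@H](Br)C[C@](C)(O)[C@@]12C=C(I)C(=O)CC2
F4 | step 11 | (3E,6S,7S,9R)-9-bromo-3-(bromomethylidene)-2-iodo-7,11,11-trimethylspiro[5.5]undec-1-en-7-ol | CC1(C)C[C@@H](Br)C[C@](C)(O)[C@@]12C=C(I)/C(=C/Br)CC2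
F5 | step 10 | (6S,7S,9R)-9-bromo-7,11,11-trimethyl-7-(triethylsilyloxy)spiro[5.5]undec-1-en-3-one | CC1(C)C[C@@H](Br)C[C@](C)(O[Si](CC)(CC)CC)[C@@]12C=CC(=O)CC2
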